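The vessel is closed, stirred and held at constant volume. The red flask in it has been followed for 4.00 min, and the green run was made earlier, with more catalyst and colder.

| flask | starting material | second substrate | capture agent | free catalyst | added ligand | temperature | remark | time |
|---|---|---|---|---|---|---|---|---|
| red | 3 M | 1.5 M | 0.30 M | 10 mM | 32 mM | 0 °C | the very flask that is asked about, followed so far |  |
| green | 3 M | 1.5 M | 0.30 M | 15 mM | 32 mM | −5 °C | run made earlier |  |
| flask | 3.0 M | 1.50 M | 0.300 M | 10 mM | 32 mM | 0 °C |  | 5.0 min |

red run (percent of the starting material charged)

| time / min | target / % | starting material / % |
|---|---|---|
| 0.333 | 7.8 | 93.1 |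
| 0.667 | 12.6 | 87.3 |
| 1.00 | 15.2 | 84.5 |
| 2.00 | 21.9 | 78.6 |
| 4.00 | 24.1 | 75.4 |

green run (percent of the starting material charged)

| time / s | target / % | starting material / % |
|---|---|---|
| 25.0 | 9.8 | 91.2 |
| 50.0 | 15.3 | 84.4 |
| 80.0 | 20.2 | 79.8 |
| 90.0 | 21.1 | 77.5 |
| 120 | 25.5 | 73.9 |

(readings scatter by 0.5 percentage points)

- south-west: change nothing and wait 2.5 min more
- north-west: at 5.0 min add free catalyst, 50.0% of the amount charged, then wait 2.5 min
- east: at 5.0 min raise the temperature by 10 K, then wait 2.5 min
- south: at 5.0 min take out 90% of the target then present, then wait 2.5 min

* target, in percent of the starting material first charged, at 5.0 min
* the option that brings most further target ("none" if no option brings more than 2 percentage points) (south-west / north-west / east / south / none)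
* target present, with what was taken out counted in, in percent of the starting material first charged, after south-west
* target present, with what was taken out counted in, in percent of the starting material first charged, after south

- what is taken out of target is counted as made
- what was read earlier has a scatter of 0.5 percentage points, one standard deviation
- steps under discussion: starting material + free catalyst <-> catalyst intermediate A; catalyst intermediate A -> free catalyst + target; second substrate + free catalyst <-> catalyst intermediate B; catalyst intermediate B -> free catalyst + second product; free catalyst + added ligand <-> idle complex; catalyst intermediate B + capture agent -> trapped intermediate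
- additions bring no volume worth counting

On the board, starting material and second substrate each bind free catalyst and leave as target and second product. Added ligand parks free catalyst as idle complex, and capture agent turns catalyst intermediate B into trapped intermediate, with no way back.

In red, target rose 6.7 percentage points from 1.00 min to 2.00 min, then 2.2 points from 2.00 min to 4.00 min, while 75.4% of the starting material stood there. Two chemists read this stall differently.

The second chemist says the catalyst is merely parked: red holds 32 mM of added ligand against 10 mM of free catalyst, and parked catalyst comes back. He carries the last rise forward at its own pace, which gives 2.8 points in the further 2.5 min. That clears the bar of 2 points, so for him waiting pays.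

The first chemist says the catalyst is being lost, so a charge of it holds a fixed amount of work. The forecast is on her side: “the catalyst is dying rather than the substrate running out”. It gives 24.9% now, 25.2% after south-west, 25.2% after south, and north-west as best.

My own reckoning takes her side too. Red's last reading, with its scatter, is 24.1% on a catalyst charge of 0.333% of the starting material, which makes 72.3. Call this the lifetime count, the target made per catalyst charged, or the turnover number. Fresh catalyst at 50.0% of the charge should then bring 12 points, where the forecast says 8 to 10. Among the steps under discussion, catalyst is lost by way of catalyst intermediate B, so with the other charges held I expect the count to fall in inverse proportion to the second substrate charged.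

The flask gives 25.5%, with north-west best, 25.9% after south-west and 25.9% after south. In the flask at 5.00 min, trapped intermediate holds 98.4% of the catalyst and idle complex 0.701%, and south-west brings 0.37 points, where the second chemist said 2.8 points. North-west brings 12 points, where the lifetime count said 12 points. Parking holds more of the catalyst in a neighbour flask with 0.075 M of capture agent: at 5.00 min it has 21.5% as idle complex, though still 57.3% trapped, and its target stands at 61.7%. For another neighbour flask with 2.5 M of second substrate and the other charges held, the count reckons to 43.4, which means 14.5% target, and that neighbour gives 15.4%.

    starting material + free catalyst ⇌ catalyst intermediate A (K = 7.50 /M, k = 2.30 /M/s, Ea = 46.0 kJ/mol, ΔH = −69.0 kJ/mol)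
    catalyst intermediate A → free catalyst + target (k = 3.50 /s, Ea = 65.0 kJ/mol)
    second substrate + free catalyst ⇌ catalyst intermediate B (K = 4.40 /M, k = 2.50 /M/s, Ea = 44.0 kJ/mol, ΔH = −45.0 kJ/mol)
    catalyst intermediate B → free catalyst + second product (k = 10.0 /s, Ea = 70.0 kJ/mol)
    free catalyst + added ligand ⇌ idle complex, settled at all times (K = 62.0 /M, ΔH = 9.00 kJ/mol)
    catalyst intermediate B + capture agent → trapped intermediate (k = 0.810 /M/s, Ea = 56.0 kJ/mol)
    (constants at 0 °C)

The numbers in the tables come from a simulation for substances that don't exist, and the scatter is random.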